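## Retrosynthetic overview

1. Vitedoin A ⇐ its bis-benzyl ether ⇐ (MnO2, i-Bu2AlH, LiBH4) a trans-1-aryl-1,2-dihydronaphthalene whose C2 carbon substituent is an acyl oxazolidinone and whose C3 carbon substituent is a methyl ester.
2. Ring B is the only ring made and is closed last among the C–C bonds: C1–C8a by cationic Friedel–Crafts alkylation, aryl trans to the C2 acyl group. A bromine para to the ring A methoxy group blocks the normal site, so closure must occur between side chain and OMe; the bromine is removed afterwards.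
3. Key fragment union: Evans syn-aldol (C1–C2) between the boron enolate of an (E)-arylidenesuccinyl oxazolidinone (ring A plus C2–C3–C4) and O-benzylvanillin (ring C). It sets C2; C1 then follows from C2 in the ring closure.
4. The arylidenesuccinate comes from a Stobbe (aldol-type) condensation of 6-bromo-O-benzylvanillin with dimethyl succinate (C3–C4). Rings A and C are both bought as vanillin benzyl ether.

Assumption: vanillin benzyl ether, dimethyl succinate and the Evans benzyl-oxazolidinone are taken as catalogue chemicals. Locants C1–C8a are those of the 1-aryl-1,2-dihydronaphthalene (C1 aryl, C2 CH2OH, C3 CHO, C7 OH, C8 OMe); the target is (1S,2R), trans.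

## Route

Step 1
Reactants: 1 4-(benzyloxy)-3-methoxybenzaldehyde
Product: 2 4-(benzyloxy)-2-bromo-5-methoxybenzaldehyde
Conditions: Br2 (1.1 equiv), NaOAc, AcOH, rt
Reagents that add atoms: bromine, BrBr
Why: Electrophilic aromatic bromination: in O-alkylated vanillins the ring methoxy group directs para, so bromine enters ortho to CHO at the position that must later be blocked, and NaOAc buffers HBr so the benzyl ether survives.

Step 2
Reactants: 2 4-(benzyloxy)-2-bromo-5-methoxybenzaldehyde; 3 dimethyl succinate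
Product: 5 (3E)-4-[4-(benzyloxy)-2-bromo-5-methoxyphenyl]-3-(methoxycarbonyl)but-3-enoic acid, via paraconate lactone 4 (not isolated)
Conditions: NaOMe, MeOH, reflux; then aq. HCl
Reagents that add atoms: none
Why: Stobbe condensation (aldol addition of the succinate enolate, lactonisation to 4, then E1cB ring opening) forms the C3–C4 bond and gives the (E)-half-ester, in which only the saturated carboxyl is free and the aryl ring sits cis to the CH2 group as the later ring closure requires.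

Step 3
Reactants: 5 (3E)-half-ester acid; 6 (S)-4-benzyl-1,3-oxazolidin-2-one
Product: 8 (4S)-4-benzyl-3-[(3E)-4-[4-(benzyloxy)-2-bromo-5-methoxyphenyl]-3-(methoxycarbonyl)but-3-enoyl]-1,3-oxazolidin-2-one, via mixed pivalic anhydride 7 (not isolated)
Conditions: t-BuCOCl, Et3N, THF, −20 °C; then 6, LiCl, −20 °C → rt
Reagents that add atoms: none
Why: N-acylation of the Evans auxiliary through the mixed pivalic anhydride: the LiCl-activated oxazolidinone attacks the unhindered carbonyl of 7 and the conjugated methyl ester is untouched.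

Step 4
Reactants: 8 (E)-arylidenesuccinyl imide; 1 4-(benzyloxy)-3-methoxybenzaldehyde
Product: 11 (4S)-4-benzyl-3-[(2S,3E)-4-[4-(benzyloxy)-2-bromo-5-methoxyphenyl]-2-[(S)-[4-(benzyloxy)-3-methoxyphenyl](hydroxy)methyl]-3-(methoxycarbonyl)but-3-enoyl]-1,3-oxazolidin-2-one, via boron enolate 9 (not isolated), via boron aldolate 10 (not isolated)
Conditions: n-Bu2BOTf, i-Pr2NEt, CH2Cl2, −78 → 0 °C; 1, −78 → 0 °C; then MeOH, aq. NaH2PO4/Na2HPO4, 30% H2O2, 0 °C
Reagents that add atoms: none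
Why: Evans syn-aldol reaction, the key intermolecular C1–C2 bond formation: soft enolisation gives the (Z)-boron enolate 9, which reacts with the aldehyde through a closed Zimmerman–Traxler transition state on the face away from the auxiliary benzyl group, fixing C2 (the carbinol centre is erased in step 5).

Step 5
Reactants: 11 syn-aldol adduct
Product: 13 methyl (3R,4S)-6-(benzyloxy)-4-[4-(benzyloxy)-3-methoxyphenyl]-3-{[(4S)-4-benzyl-2-oxo-1,3-oxazolidin-3-yl]carbonyl}-8-bromo-5-methoxy-3,4-dihydronaphthalene-2-carboxylate (3,4-trans), via benzylic cation 12 (not isolated)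
Conditions: CF3CO2H, CH2Cl2, 0 °C → rt
Reagents that add atoms: none
Why: Intramolecular Friedel–Crafts alkylation: the p-alkoxybenzylic cation 12 closes ring B onto ring A, and because the position para to OMe carries bromine the only reachable ring carbon is the one between the side chain and OMe; the aryl group enters anti to the C2 acyl substituent (both pseudo-axial, away from the peri OMe), which sets C1 trans to C2.

Step 6
Reactants: 13 bromo imide ester
Product: 14 methyl (3R,4S)-6-(benzyloxy)-4-[4-(benzyloxy)-3-methoxyphenyl]-3-{[(4S)-4-benzyl-2-oxo-1,3-oxazolidin-3-yl]carbonyl}-5-methoxy-3,4-dihydronaphthalene-2-carboxylate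
Conditions: n-Bu3SnH, AIBN (cat.), toluene, 90 °C
Reagents that add atoms: none
Why: Radical chain hydrodehalogenation with tin hydride removes the blocking bromine under neutral conditions, so the enolisable C2–H next to the imide, the enoate and the benzyl ethers are left alone.

Step 7
Reactants: 14 imide ester
Product: 15 methyl (3R,4S)-6-(benzyloxy)-4-[4-(benzyloxy)-3-methoxyphenyl]-3-(hydroxymethyl)-5-methoxy-3,4-dihydronaphthalene-2-carboxylate
Conditions: LiBH4, MeOH (1 equiv), THF, 0 °C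
Reagents that add atoms: none
Why: Reductive cleavage of the N-acyl oxazolidinone with LiBH4, which attacks the activated imide carbonyl far faster than the conjugated methyl ester and releases the auxiliary without enolising C2.

Step 8
Reactants: 15 hydroxy ester
Product: 16 [(1S,2R)-7-(benzyloxy)-1-[4-(benzyloxy)-3-methoxyphenyl]-8-methoxy-1,2-dihydronaphthalene-2,3-diyl]dimethanol
Conditions: i-Bu2AlH, CH2Cl2, −78 → −40 °C; aq. KNaC4H4O6
Reagents that add atoms: none
Why: i-Bu2AlH 1,2-reduction of the α,β-unsaturated ester to the allylic alcohol at low temperature, without conjugate reduction.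

Step 9
Reactants: 16 diol
Product: 17 (3R,4S)-6-(benzyloxy)-4-[4-(benzyloxy)-3-methoxyphenyl]-3-(hydroxymethyl)-5-methoxy-3,4-dihydronaphthalene-2-carbaldehyde
Conditions: MnO2 (activated, excess), CH2Cl2, rt
Reagents that add atoms: none
Why: Chemoselective MnO2 oxidation of the allylic, styrene-conjugated primary alcohol to the enal; the saturated primary alcohol at C2 is inert and lactol formation is disfavoured because it would force the C1 aryl group out of its pseudo-axial position.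

Step 10
Reactants: 17 bis-benzyl ether of the target
Product: 18 vitedoin A, (3R,4S)-6-hydroxy-4-(4-hydroxy-3-methoxyphenyl)-3-(hydroxymethyl)-5-methoxy-3,4-dihydronaphthalene-2-carbaldehyde
Conditions: BCl3, C6HMe5, CH2Cl2, −78 °C; then MeOH
Reagents that add atoms: none
Why: Lewis-acid debenzylation of both aryl benzyl ethers at −78 °C with pentamethylbenzene as benzyl-cation scavenger; no hydrogenation is involved, so the C3=C4 bond and the aldehyde survive, and the methyl ethers are not cleaved at this temperature.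

## Compound list

1 | 4-(benzyloxy)-3-methoxybenzaldehyde | COc1cc(C=O)ccc1OCc1ccccc1 | starting material
2 | 4-(benzyloxy)-2-bromo-5-methoxybenzaldehyde | COc1cc(C=O)c(Br)cc1OCc1ccccc1 | intermediate
3 | dimethyl succinate | COC(=O)CCC(=O)OC | starting material
4 | methyl 2-[4-(benzyloxy)-2-bromo-5-methoxyphenyl]-5-oxooxolane-3-carboxylate (paraconate lactone, stereoisomer mixture, not isolated) | COC(=O)C1CC(=O)OC1c1cc(OC)c(OCc2ccccc2)cc1Br | intermediate
5 | (3E)-4-[4-(benzyloxy)-2-bromo-5-methoxyphenyl]-3-(methoxycarbonyl)but-3-enoic acid | COC(=O)/C(=C/c1cc(OC)c(OCc2ccccc2)cc1Br)CC(=O)O | intermediate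
6 | (S)-4-benzyl-1,3-oxazolidin-2-one | O=C1N[C@@H](Cc2ccccc2)CO1 | starting material
7 | mixed pivalic anhydride of 5 (not isolated) | COC(=O)/C(=C/c1cc(OC)c(OCc2ccccc2)cc1Br)CC(=O)OC(=O)C(C)(C)C | intermediate
8 | (4S)-4-benzyl-3-[(3E)-4-[4-(benzyloxy)-2-bromo-5-methoxyphenyl]-3-(methoxycarbonyl)but-3-enoyl]-1,3-oxazolidin-2-one | COC(=O)/C(=C/c1cc(OC)c(OCc2ccccc2)cc1Br)CC(=O)N1[C@@H](Cc2ccccc2)COC1=O | intermediate
9 | di-n-butylboron (Z)-enolate of 8 (not isolated) | COC(=O)/C(=C/c1cc(OC)c(OCc2ccccc2)cc1Br)/C=C(\OB(CCCC)CCCC)N1[C@@H](Cc2ccccc2)COC1=O | intermediate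
10 | di-n-butylboron aldolate of 11 (not isolated) | COC(=O)/C(=C/c1cc(OC)c(OCc2ccccc2)cc1Br)[C@@H]([C@H](OB(CCCC)CCCC)c1ccc(OCc2ccccc2)c(OC)c1)C(=O)N1[C@@H](Cc2ccccc2)COC1=O | intermediate
11 | (4S)-4-benzyl-3-[(2S,3E)-4-[4-(benzyloxy)-2-bromo-5-methoxyphenyl]-2-[(S)-[4-(benzyloxy)-3-methoxyphenyl](hydroxy)methyl]-3-(methoxycarbonyl)but-3-enoyl]-1,3-oxazolidin-2-one (syn-aldol) | COC(=O)/C(=C/c1cc(OC)c(OCc2ccccc2)cc1Br)[C@@H]([C@H](O)c1ccc(OCc2ccccc2)c(OC)c1)C(=O)N1[C@@H](Cc2ccccc2)COC1=O | intermediate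
12 | p-alkoxybenzylic cation from 11 (not isolated) | COC(=O)/C(=C/c1cc(OC)c(OCc2ccccc2)cc1Br)[C@@H]([CH+]c1ccc(OCc2ccccc2)c(OC)c1)C(=O)N1[C@@H](Cc2ccccc2)COC1=O | intermediate
13 | methyl (3R,4S)-6-(benzyloxy)-4-[4-(benzyloxy)-3-methoxyphenyl]-3-{[(4S)-4-benzyl-2-oxo-1,3-oxazolidin-3-yl]carbonyl}-8-bromo-5-methoxy-3,4-dihydronaphthalene-2-carboxylate | COC(=O)C1=Cc2c(Br)cc(OCc3ccccc3)c(OC)c2[C@H](c2ccc(OCc3ccccc3)c(OC)c2)[C@H]1C(=O)N1[C@@H](Cc2ccccc2)COC1=O | intermediate
14 | methyl (3R,4S)-6-(benzyloxy)-4-[4-(benzyloxy)-3-methoxyphenyl]-3-{[(4S)-4-benzyl-2-oxo-1,3-oxazolidin-3-yl]carbonyl}-5-methoxy-3,4-dihydronaphthalene-2-carboxylate | COC(=O)C1=Cc2ccc(OCc3ccccc3)c(OC)c2[C@H](c2ccc(OCc3ccccc3)c(OC)c2)[C@H]1C(=O)N1[C@@H](Cc2ccccc2)COC1=O | intermediate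
15 | methyl (3R,4S)-6-(benzyloxy)-4-[4-(benzyloxy)-3-methoxyphenyl]-3-(hydroxymethyl)-5-methoxy-3,4-dihydronaphthalene-2-carboxylate | COC(=O)C1=Cc2ccc(OCc3ccccc3)c(OC)c2[C@H](c2ccc(OCc3ccccc3)c(OC)c2)[C@H]1CO | intermediate
16 | [(1S,2R)-7-(benzyloxy)-1-[4-(benzyloxy)-3-methoxyphenyl]-8-methoxy-1,2-dihydronaphthalene-2,3-diyl]dimethanol | OCC1=Cc2ccc(OCc3ccccc3)c(OC)c2[C@H](c2ccc(OCc3ccccc3)c(OC)c2)[C@H]1CO | intermediate
17 | (3R,4S)-6-(benzyloxy)-4-[4-(benzyloxy)-3-methoxyphenyl]-3-(hydroxymethyl)-5-methoxy-3,4-dihydronaphthalene-2-carbaldehyde | O=CC1=Cc2ccc(OCc3ccccc3)c(OC)c2[C@H](c2ccc(OCc3ccccc3)c(OC)c2)[C@H]1CO | intermediate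
18 | vitedoin A, (3R,4S)-6-hydroxy-4-(4-hydroxy-3-methoxyphenyl)-3-(hydroxymethyl)-5-methoxy-3,4-dihydronaphthalene-2-carbaldehyde | COc1cc([C@H]2c3c(ccc(O)c3OC)C=C(C=O)[C@@H]2CO)ccc1O | target

## Step count and risks

Total steps: 10. Longest linear sequence: 10 steps (1 → 2 → 5 → 8 → 11 → 13 → 14 → 15 → 16 → 17 → 18).

**Most likely to fail, first: step 5 (ring closure).** Closure has to occur at the hindered carbon between side chain and OMe of a ring that is deactivated by the conjugated ester. The cation can instead lose the C2 proton to a 2,3-dibenzylidene system, which would erase C2. The fallback closes the ring at the alcohol oxidation level, where ring A carries a donor styrene instead of an acceptor acrylate and C2–H is no longer next to a carbonyl. It sets out from 11: LiAlH4, THF, −20 °C reduces imide and enoate together to the bromo triol F6. Ac2O, pyridine gives the triacetate F7. BF3·OEt2, CH2Cl2, −40 °C ionises only the secondary p-alkoxybenzylic acetate and closes to the trans bromo diacetate F8. n-Bu3SnH/AIBN gives the diacetate F9, and K2CO3, MeOH delivers the diol 16, where the route is rejoined.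

**Second: step 4 (boron aldol).** The imide is hindered and doubly unsaturated; enolisation may be sluggish or conversion with the electron-rich aldehyde poor. The fallback makes the C1–C2 bond by Claisen-type C-acylation and reduces afterwards. It sets out from 5: the same mixed-anhydride coupling (through 7) with (R)-4-benzyl-1,3-oxazolidin-2-one gives the (4R)-imide F1. LiN(i-Pr)2, THF, −78 °C and then commercial 4-(benzyloxy)-3-methoxybenzoyl chloride give the β-keto imide F2. The chelated lithium (Z)-enolate is acylated on the face opposite to that used by the boron aldol, which is why the other auxiliary enantiomer is taken; C2 then has the same spatial arrangement as in 11. Zn(BH4)2, CH2Cl2, −20 °C gives the β-hydroxy imide F3; either carbinol epimer serves because that centre is ionised next. CF3CO2H as in step 5 gives the cyclised bromo imide ester F4, n-Bu3SnH/AIBN gives the debrominated imide ester F5, and LiBH4 releases the (R)-auxiliary and delivers 15, where the route is rejoined.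

**Third: step 10 (final debenzylation).** BCl3 meets an enal, a free primary alcohol and a doubly benzylic C–H in the last step. The fallback moves the debenzylation to a robust intermediate and switches to fluoride-labile phenol protection. It sets out from 14: BCl3, C6HMe5, CH2Cl2, −78 °C gives the bisphenol F10. i-Pr3SiCl, imidazole, DMF gives the bis(triisopropylsilyl) ether F11. LiAlH4, THF, −20 °C gives the silyl-protected diol F12, and MnO2 gives the silyl-protected hydroxy enal F13. HF·pyridine, THF, 0 °C then gives 18 directly.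

## Further compounds

F1 | step 4 | (4R)-4-benzyl-3-[(3E)-4-[4-(benzyloxy)-2-bromo-5-methoxyphenyl]-3-(methoxycarbonyl)but-3-enoyl]-1,3-oxazolidin-2-one | COC(=O)/C(=C/c1cc(OC)c(OCc2ccccc2)cc1Br)CC(=O)N1[C@H](Cc2ccccc2)COC1=O
F2 | step 4 | (4R)-4-benzyl-3-[(2S,3E)-2-[4-(benzyloxy)-3-methoxybenzoyl]-4-[4-(benzyloxy)-2-bromo-5-methoxyphenyl]-3-(methoxycarbonyl)but-3-enoyl]-1,3-oxazolidin-2-one | COC(=O)/C(=C/c1cc(OC)c(OCc2ccccc2)cc1Br)[C@@H](C(=O)c1ccc(OCc2ccccc2)c(OC)c1)C(=O)N1[C@H](Cc2ccccc2)COC1=O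
F3 | step 4 | (4R)-4-benzyl-3-[(2S,3E)-4-[4-(benzyloxy)-2-bromo-5-methoxyphenyl]-2-[[4-(benzyloxy)-3-methoxyphenyl](hydroxy)methyl]-3-(methoxycarbonyl)but-3-enoyl]-1,3-oxazolidin-2-one (carbinol epimers) | COC(=O)/C(=C/c1cc(OC)c(OCc2ccccc2)cc1Br)[C@@H](C(O)c1ccc(OCc2ccccc2)c(OC)c1)C(=O)N1[C@H](Cc2ccccc2)COC1=O
F4 | step 4 | methyl (3R,4S)-6-(benzyloxy)-4-[4-(benzyloxy)-3-methoxyphenyl]-3-{[(4R)-4-benzyl-2-oxo-1,3-oxazolidin-3-yl]carbonyl}-8-bromo-5-methoxy-3,4-dihydronaphthalene-2-carboxylate | COC(=O)C1=Cc2c(Br)cc(OCc3ccccc3)c(OC)c2[C@H](c2ccc(OCc3ccccc3)c(OC)c2)[C@H]1C(=O)N1[C@H](Cc2ccccc2)COC1=O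
F5 | step 4 | methyl (3R,4S)-6-(benzyloxy)-4-[4-(benzyloxy)-3-methoxyphenyl]-3-{[(4R)-4-benzyl-2-oxo-1,3-oxazolidin-3-yl]carbonyl}-5-methoxy-3,4-dihydronaphthalene-2-carboxylate | COC(=O)C1=Cc2ccc(OCc3ccccc3)c(OC)c2[C@H](c2ccc(OCc3ccccc3)c(OC)c2)[C@H]1C(=O)N1[C@H](Cc2ccccc2)COC1=O
F6 | step 5 | (2R,3E)-3-{[4-(benzyloxy)-2-bromo-5-methoxyphenyl]methylidene}-2-[(S)-[4-(benzyloxy)-3-methoxyphenyl](hydroxy)methyl]butane-1,4-diol | OC/C(=C/c1cc(OC)c(OCc2ccccc2)cc1Br)[C@@H]([C@H](O)c1ccc(OCc2ccccc2)c(OC)c1)CO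
F7 | step 5 | triacetate of F6 | CC(=O)OC/C(=C/c1cc(OC)c(OCc2ccccc2)cc1Br)[C@@H]([C@H](OC(C)=O)c1ccc(OCc2ccccc2)c(OC)c1)COC(C)=O
F8 | step 5 | [(1S,2R)-7-(benzyloxy)-1-[4-(benzyloxy)-3-methoxyphenyl]-5-bromo-8-methoxy-1,2-dihydronaphthalene-2,3-diyl]bis(methylene) diacetate | CC(=O)OCC1=Cc2c(Br)cc(OCc3ccccc3)c(OC)c2[C@H](c2ccc(OCc3ccccc3)c(OC)c2)[C@H]1COC(C)=O
F9 | step 5 | [(1S,2R)-7-(benzyloxy)-1-[4-(benzyloxy)-3-methoxyphenyl]-8-methoxy-1,2-dihydronaphthalene-2,3-diyl]bis(methylene) diacetate | CC(=O)OCC1=Cc2ccc(OCc3ccccc3)c(OC)c2[C@H](c2ccc(OCc3ccccc3)c(OC)c2)[C@H]1COC(C)=O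
F10 | step 10 | methyl (3R,4S)-3-{[(4S)-4-benzyl-2-oxo-1,3-oxazolidin-3-yl]carbonyl}-6-hydroxy-4-(4-hydroxy-3-methoxyphenyl)-5-methoxy-3,4-dihydronaphthalene-2-carboxylate | COC(=O)C1=Cc2ccc(O)c(OC)c2[C@H](c2ccc(O)c(OC)c2)[C@H]1C(=O)N1[C@@H](Cc2ccccc2)COC1=O
F11 | step 10 | bis(triisopropylsilyl) ether of F10 | COC(=O)C1=Cc2ccc(O[Si](C(C)C)(C(C)C)C(C)C)c(OC)c2[C@H](c2ccc(O[Si](C(C)C)(C(C)C)C(C)C)c(OC)c2)[C@H]1C(=O)N1[C@@H](Cc2ccccc2)COC1=O
F12 | step 10 | [(1S,2R)-8-methoxy-1-{3-methoxy-4-[(triisopropylsilyl)oxy]phenyl}-7-[(triisopropylsilyl)oxy]-1,2-dihydronaphthalene-2,3-diyl]dimethanol | OCC1=Cc2ccc(O[Si](C(C)C)(C(C)C)C(C)C)c(OC)c2[C@H](c2ccc(O[Si](C(C)C)(C(C)C)C(C)C)c(OC)c2)[C@H]1CO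
F13 | step 10 | (3R,4S)-3-(hydroxymethyl)-5-methoxy-4-{3-methoxy-4-[(triisopropylsilyl)oxy]phenyl}-6-[(triisopropylsilyl)oxy]-3,4-dihydronaphthalene-2-carbaldehyde | O=CC1=Cc2ccc(O[Si](C(C)C)(C(C)C)C(C)C)c(OC)c2[C@H](c2ccc(O[Si](C(C)C)(C(C)C)C(C)C)c(OC)c2)[C@H]1CO
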